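## The problem

Target 16 consists of three benzene rings joined by two diaryl ether oxygens: a central, fully substituted hydroquinone (ring B: two hydroxyls, two bromines and two aryloxy groups, each pair para) and two identical 2,3,5-tribromo-4-hydroxyphenoxy units (rings A and C). There is no stereocentre and the constitution is centrosymmetric, so the synthesis can be run in both directions at once, but every step must then succeed twice on one molecule. The hard bonds are the two aryl–O–aryl links: on ring B each oxygen sits between a bromine and a hydroxyl, on the outer ring it sits next to a bromine, and eight aryl bromides make a late copper- or palladium-mediated etherification unattractive. The ring B hydroquinone is easily oxidised to a quinone and must stay masked while bromine or another oxidant is present, and the aryl bromides will not tolerate organolithium reagents, hydrogenation or zerovalent palladium. The bromine count on each outer ring must be exact: both carbons next to the hydroxyl, but only one of the two carbons next to the ether oxygen. The feature that opens the route is that in rings A and C the ether carbon C1 and the hydroxyl carbon C4 are para, which is the pattern formed when a 2-siloxybuta-1,3-diene adds to an acrylate whose alpha carbon carries the ring B oxygen. The ether oxygen can therefore be fixed to ring B first, at a primary carbon, and the outer ring built around it; since ring B has no hydrogen, bromine introduced afterwards can only enter rings A and C.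

## Retrosynthesis

**16 to 15 (two O–CH3 bonds).** The ring B hydroquinone is carried as its dimethyl ether 15 until the last step, because the free hydroquinone would be oxidised by bromine and by the dehydrogenating reagent. Methyl is preferred over benzyl (hydrogenolysis would strip bromine) and over silyl (lost under the basic steps), and it arrives at no cost from methoxide and bromanil 1. The forward reaction must cleave two hindered methyl aryl ethers without touching diaryl ethers or C–Br bonds, which BBr3 does.

**15 to 13 (six C–Br bonds on rings A and C).** Cutting all outer-ring bromines gives bis-phenol 13, whose ring B is fully substituted and therefore inert to electrophilic substitution. Carrying these bromines through the ring construction instead would expose them to heat and base and crowd the cycloaddition. The forward step must deliver three bromines per ring: two ortho to the hydroxyl (fast, via tetrabromide 14) and one ortho to the ether oxygen.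

**13 to 11 to 10 (retro-aromatisation; one C–CO2Me bond per outer ring restored).** Each 4-aryloxyphenol ring of 13 is traced to a 4-aryloxy-4-methoxycarbonylcyclohexa-2,5-dienone (11), which aromatises with loss of CO2 once the ester is hydrolysed (through carboxylate 12). Dienone 11 comes from the saturated keto ester 10 by dehydrogenation. The order is deliberate: if the ester were hydrolysed before both ring double bonds were in place, the half-oxidised ring would decarboxylate as a vinylogous beta-keto acid to a non-aromatic enone or enol ether, a dead end from which the ring B phenol can be lost by hydrolysis. Keeping the ester until 11 leaves aromatisation as the only outlet.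

**10 to 7 plus two molecules of 8 (four C–C bonds, two rings; the key cut).** Each 4,4-disubstituted cyclohexanone of 10 is the hydrolysed Diels–Alder adduct (9) of 2-(trimethylsilyloxy)buta-1,3-diene 8 and a 2-aryloxyacrylate arm of 7. The neighbouring cut, a direct aryl–O bond formation between a ring B phenoxide and a polybrominated arene, would require substitution at a carbon flanked by bromine in the presence of many competing C–Br bonds. The cycloaddition forms only C–C bonds and places the ketone para to the ether carbon by the ordinary regiochemical rule. The precursor 7 is an acyclic, achiral bis-acrylate.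

**7 to 5 (two C=CH2 bonds).** The acrylate methylene groups are removed to give bis(aryloxyacetate) 5. The forward step is an alpha-methylenation that proceeds through formyl enolate 6 and avoids strong amide bases near the aryl bromides.

**5 to 3 plus two molecules of 4 (two O–CH2 bonds).** The oxygen–carbon bond that later becomes the diaryl ether is made here, by Williamson alkylation of both hydroxyls of hydroquinone 3 with two molecules of methyl bromoacetate 4. The reaction takes place at a primary carbon, where the two ortho substituents of ring B matter little.

**3 to 2 to 1.** Hydroquinone 3 is the reduction product of 2,5-dibromo-3,6-dimethoxy-1,4-benzoquinone 2, which arises from bromanil 1 by twofold addition–elimination of methoxide. Bromanil 1 thus supplies ring B with all six substituents in place.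

## Roads not taken

Alternative 1: Ring B would be built instead of rings A and C. A squarate-derived 4-alkenyl-4-hydroxycyclobutenone A1 carrying two 4-methoxyphenoxy groups would be heated; opening of the four-membered ring to a dienylketene and six-electron ring closure would form one C–C bond and give 2,5-bis(4-methoxyphenoxy)benzene-1,4-diol A2.
- Merits: the rearrangement is regiospecific, needs no oxidant and delivers the aromatic ring directly, whereas the chosen plan needs a dehydrogenation and a decarboxylation to reach the aromatic level.
- Weak points: this road constructs the one ring that bromanil 1 already supplies fully substituted. A1 needs several steps of cyclobutenedione chemistry, including an organolithium addition. A2 still lacks all eight bromines, and two of them must enter an unprotected, electron-rich hydroquinone that bromine would oxidise to a quinone.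
- Comparison: the late halogenation burden is heavier (eight C–Br bonds against six) and includes the same "one of two ortho positions" problem on the outer rings. The chosen plan keeps the ring synthesis for the rings that need it and buys ring B.

Alternative 2: The ether bonds would be made by substitution of an aryl fluoride activated by an ortho nitro group, 1,3-dibromo-5-fluoro-2-methoxy-4-nitrobenzene A3, by the dianion of 3. Reduction would give bis-aniline A4, and double diazotisation with an alkyl nitrite and bromine transfer from CuBr2 would give 1,4-dibromo-2,5-dimethoxy-3,6-bis(2,3,5-tribromo-4-methoxyphenoxy)benzene A5; no ring is closed.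
- Merits: the nitro group both activates the etherification and marks the carbon that receives the odd bromine, so the position and number of bromines on rings A and C are fixed beyond doubt. In this respect the road is better than the chosen plan, whose step 8 relies on stoichiometry and rate differences.
- Weak points: the doubly flanked, easily oxidised dianion of 3 must attack twice at a crowded carbon of a nitroarene that is itself an oxidant, with a bromine ortho to the nitro group as a competing leaving group. A3 needs its own multistep preparation. The nitro groups must be reduced without hydrodebromination, and two hindered diazonium groups must be replaced without loss to reduction.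
- Comparison: the chosen plan sets against the better regiocontrol an ether bond formed by a safe alkylation, cheaper inputs and no diazonium chemistry. A5 is also the compound at which the fallback for step 8 arrives.

Alternative 3: The shortest road would be anodic oxidation of 2,3,6-tribromophenol A7 in the presence of the dianion of bromanilic acid A6, forming both C–O bonds at the para carbons of two phenol units and giving quinone A8, 2,5-dibromo-3,6-bis(2,3,5-tribromo-4-hydroxyphenoxy)-1,4-benzoquinone. One reduction would then give 16.
- Merits: two steps from simple materials, all bromines in place from the start and no protecting group. If it worked, no other plan could compete on step economy.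
- Weak points: the oxidised form of A7 is far more likely to be captured by its own phenol or phenolate (C–O and C–C oligomers) than by the weakly nucleophilic, charge-delocalised oxygen of the A6 dianion. The 4-aryloxyphenol units of A8 are easier to oxidise than A7 and would be taken on to quinones with loss of the new ether. A8 is also a vinylogous aryl ester open to addition–elimination by any phenolate present.
- Comparison: the chosen plan is much longer, but each of its bond formations has a predictable chemoselectivity.

Key step: step 5

Assumption: 16 has no stereocentre and rotation about the aryl–oxygen bonds is taken as fast, so no atropisomer needs control. Compounds 6 and 9 and some fallback compounds are isomer mixtures that converge on one successor and are written without stereodescriptors.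

## Route

Step 1
Reactants: 1 bromanil (2,3,5,6-tetrabromo-1,4-benzoquinone)
Product: 2 2,5-dibromo-3,6-dimethoxy-1,4-benzoquinone
Conditions: NaOMe (2.05 equiv), MeOH, 0 °C to rt
Reagents that add atoms: sodium methoxide, [Na+].[O-]C
Why: Twofold addition–elimination of methoxide on a haloquinone; the first methoxy group turns its own enone arm into a vinylogous ester, so the second methoxide enters the other arm and the 2,5-dibromo-3,6-dimethoxy isomer is expected, as is usual for tetrahaloquinones.

Step 2
Reactants: 2 2,5-dibromo-3,6-dimethoxy-1,4-benzoquinone
Product: 3 2,5-dibromo-3,6-dimethoxybenzene-1,4-diol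
Conditions: Na2S2O4, EtOAc/H2O, rt, argon
Reagents that add atoms: none
Why: Dithionite reduction of a quinone to its hydroquinone leaves aryl bromides and methyl ethers alone; 3 is kept under argon and used at once because it reoxidises in air.

Step 3
Reactants: 3 2,5-dibromo-3,6-dimethoxybenzene-1,4-diol; 4 methyl bromoacetate (two equivalents react, one at each hydroxyl)
Product: 5 dimethyl 2,2'-[(2,5-dibromo-3,6-dimethoxy-1,4-phenylene)bis(oxy)]diacetate
Conditions: 4 (2.4 equiv), K2CO3 (3 equiv), degassed DMF, rt to 50 °C, argon
Reagents that add atoms: methyl bromoacetate (second equivalent of 4), COC(=O)CBr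
Why: Twofold Williamson ether synthesis, in which each phenoxide of 3 displaces bromide from one molecule of 4 by SN2 at an activated primary carbon, tolerating the two ortho substituents on each phenoxide. This is the step that fixes the future diaryl ether oxygen to its second carbon.

Step 4
Reactants: 5 dimethyl 2,2'-[(2,5-dibromo-3,6-dimethoxy-1,4-phenylene)bis(oxy)]diacetate
Product: 7 dimethyl 2,2'-[(2,5-dibromo-3,6-dimethoxy-1,4-phenylene)bis(oxy)]diacrylate, via bis(formyl ester) disodium enolate 6 (not isolated)
Conditions: NaH (2.5 equiv), HCO2Me (excess), THF, 0 °C to rt; then aq. CH2O (from paraformaldehyde, excess), K2CO3, THF/H2O, 0 °C to rt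
Reagents that add atoms: formaldehyde (from paraformaldehyde), C=O
Why: Crossed Claisen formylation of the aryloxyacetate (with methyl formate) gives enolate 6, which undergoes deformylative methylenation: aldol addition to formaldehyde, formyl transfer to the new alkoxide and E1cB loss of formate leave the C=CH2 group on each arm; no amide base or low-temperature metalation is needed beside the aryl bromides.

Step 5
Reactants: 7 dimethyl 2,2'-[(2,5-dibromo-3,6-dimethoxy-1,4-phenylene)bis(oxy)]diacrylate; 8 2-(trimethylsilyloxy)buta-1,3-diene (two equivalents react, one at each acrylate arm)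
Product: 10 dimethyl 1,1'-[(2,5-dibromo-3,6-dimethoxy-1,4-phenylene)bis(oxy)]bis(4-oxocyclohexane-1-carboxylate), via bis(silyl enol ether) cycloadduct 9 (not isolated)
Conditions: 8 (8 equiv), BHT (cat.), toluene, sealed tube, 150 °C; then 1 M HCl, THF, rt
Reagents that add atoms: 2-(trimethylsilyloxy)buta-1,3-diene (second equivalent of 8), C=CC(=C)O[Si](C)(C)C
Why: Each acrylate arm of 7 undergoes a thermal, concerted but asynchronous [4+2] cycloaddition of normal electron demand with one molecule of diene 8; the closest known reaction type is the Diels–Alder addition of 2-siloxybuta-1,3-dienes to 2-acyloxy- and 2-alkoxyacrylates, which gives 4,4-disubstituted cyclohexanones after hydrolysis. The diene CH2 next to the siloxy carbon (largest HOMO coefficient) bonds to the acrylate CH2 (largest LUMO coefficient) and the other diene terminus bonds to the oxygen-bearing alpha carbon, so the siloxy carbon and the ether carbon end up para. Each six-membered carbocycle closes by an intermolecular cycloaddition that forms two sigma bonds suprafacially on both partners, and the two arms react independently. No stereocentre is created in the product: the quaternary carbon of 9 is stereogenic only while the enol ether double bond is present, so 9 is a mixture of meso and racemic forms that converge on achiral 10 on hydrolysis, and endo or exo approach is immaterial. The only selectivity needed is para over meta regiochemistry, secured because the siloxy donor and the ester acceptor polarise the two components in the same sense. Bonding starts at the unhindered acrylate CH2, so the transition state tolerates the bulky aryloxy group on the alpha carbon, and the two bromines on ring B make that aryloxy group a weaker donor than an alkoxy group, which keeps the dienophile reactive. BHT suppresses radical polymerisation of 7, excess 8 compensates for diene dimerisation, and dilute acid cleaves the silyl enol ethers without touching the methyl esters or aryl ethers.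

Step 6
Reactants: 10 dimethyl 1,1'-[(2,5-dibromo-3,6-dimethoxy-1,4-phenylene)bis(oxy)]bis(4-oxocyclohexane-1-carboxylate)
Product: 11 dimethyl 1,1'-[(2,5-dibromo-3,6-dimethoxy-1,4-phenylene)bis(oxy)]bis(4-oxocyclohexa-2,5-diene-1-carboxylate)
Conditions: IBX (2-iodoxybenzoic acid, 8 equiv), DMSO, 80 °C
Reagents that add atoms: none
Why: IBX dehydrogenation of cyclohexanones through the enol and a pentavalent iodine intermediate introduces both alpha,beta double bonds of each ring; the quaternary C1 has no hydrogen, so the product stops at the cross-conjugated dienone, and the metal-free oxidant leaves the aryl bromides and the fully substituted ring B alone.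

Step 7
Reactants: 11 dimethyl 1,1'-[(2,5-dibromo-3,6-dimethoxy-1,4-phenylene)bis(oxy)]bis(4-oxocyclohexa-2,5-diene-1-carboxylate)
Product: 13 4,4'-[(2,5-dibromo-3,6-dimethoxy-1,4-phenylene)bis(oxy)]diphenol, via bis(dienone carboxylate) dilithium salt 12 (not isolated)
Conditions: LiOH, THF/H2O, 0 °C to rt; then 1 M HCl
Reagents that add atoms: none
Why: Ester hydrolysis gives carboxylate 12, which loses CO2 spontaneously because the electron pair left at C1 is that of a phenoxide (decarboxylative aromatisation of a 4-carboxycyclohexa-2,5-dienone); direct acyl cleavage by hydroxide at the ester would lead to the same phenoxide, so both pathways converge on 13 with the aryl ether intact.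

Step 8
Reactants: 13 4,4'-[(2,5-dibromo-3,6-dimethoxy-1,4-phenylene)bis(oxy)]diphenol
Product: 15 1,4-dibromo-2,5-dimethoxy-3,6-bis(2,3,5-tribromo-4-hydroxyphenoxy)benzene, via tetrabromide 14 (not isolated)
Conditions: Br2 (6.1 equiv), glacial AcOH, rt then 45 °C, dark
Reagents that add atoms: bromine, BrBr
Why: Electrophilic aromatic bromination: the hydroxyl directs the first two bromines of each outer ring to its ortho positions (14), the ether oxygen then directs one more to an adjacent carbon, and a fourth is disfavoured by the added deactivation and by crowding on both sides of the remaining hydrogen; ring B has no hydrogen and cannot react.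

Step 9
Reactants: 15 1,4-dibromo-2,5-dimethoxy-3,6-bis(2,3,5-tribromo-4-hydroxyphenoxy)benzene
Product: 16 2,5-dibromo-3,6-bis(2,3,5-tribromo-4-hydroxyphenoxy)benzene-1,4-diol (CNP0163357.0)
Conditions: BBr3 (excess), CH2Cl2, −78 °C to rt; then H2O, argon
Reagents that add atoms: none
Why: Lewis acid cleavage of methyl aryl ethers by BBr3 (bromide attacks the methyl carbon of the boron-complexed ether); diaryl ethers and aryl bromides are inert, and the hydroquinone is worked up under argon to avoid reoxidation.

## Compound list

1 | bromanil (2,3,5,6-tetrabromo-1,4-benzoquinone) | O=C1C(Br)=C(Br)C(=O)C(Br)=C1Br | starting material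
2 | 2,5-dibromo-3,6-dimethoxy-1,4-benzoquinone | O=C1C(Br)=C(OC)C(=O)C(Br)=C1OC | intermediate
3 | 2,5-dibromo-3,6-dimethoxybenzene-1,4-diol | Oc1c(Br)c(OC)c(O)c(Br)c1OC | intermediate
4 | methyl bromoacetate | COC(=O)CBr | starting material
5 | dimethyl 2,2'-[(2,5-dibromo-3,6-dimethoxy-1,4-phenylene)bis(oxy)]diacetate | COC(=O)COc1c(Br)c(OC)c(OCC(=O)OC)c(Br)c1OC | intermediate
6 | disodium salt of dimethyl 2,2'-[(2,5-dibromo-3,6-dimethoxy-1,4-phenylene)bis(oxy)]bis(3-hydroxyprop-2-enoate), enolate geometry not defined | COC(=O)C(=C[O-])Oc1c(Br)c(OC)c(OC(=C[O-])C(=O)OC)c(Br)c1OC.[Na+].[Na+] | intermediate (not isolated)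
7 | dimethyl 2,2'-[(2,5-dibromo-3,6-dimethoxy-1,4-phenylene)bis(oxy)]diacrylate | COc1c(Br)c(OC(=C)C(=O)OC)c(OC)c(Br)c1OC(=C)C(=O)OC | intermediate
8 | 2-(trimethylsilyloxy)buta-1,3-diene | C=CC(=C)O[Si](C)(C)C | starting material
9 | dimethyl 1,1'-[(2,5-dibromo-3,6-dimethoxy-1,4-phenylene)bis(oxy)]bis[4-(trimethylsilyloxy)cyclohex-3-ene-1-carboxylate], mixture of meso and racemic forms | COc1c(Br)c(OC2(CCC(O[Si](C)(C)C)=CC2)C(=O)OC)c(OC)c(Br)c1OC3(CCC(O[Si](C)(C)C)=CC3)C(=O)OC | intermediate (not isolated)
10 | dimethyl 1,1'-[(2,5-dibromo-3,6-dimethoxy-1,4-phenylene)bis(oxy)]bis(4-oxocyclohexane-1-carboxylate) | COc1c(Br)c(OC2(CCC(=O)CC2)C(=O)OC)c(OC)c(Br)c1OC3(CCC(=O)CC3)C(=O)OC | intermediate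
11 | dimethyl 1,1'-[(2,5-dibromo-3,6-dimethoxy-1,4-phenylene)bis(oxy)]bis(4-oxocyclohexa-2,5-diene-1-carboxylate) | COc1c(Br)c(OC2(C=CC(=O)C=C2)C(=O)OC)c(OC)c(Br)c1OC3(C=CC(=O)C=C3)C(=O)OC | intermediate
12 | dilithium 1,1'-[(2,5-dibromo-3,6-dimethoxy-1,4-phenylene)bis(oxy)]bis(4-oxocyclohexa-2,5-diene-1-carboxylate) | COc1c(Br)c(OC2(C=CC(=O)C=C2)C(=O)[O-])c(OC)c(Br)c1OC3(C=CC(=O)C=C3)C(=O)[O-].[Li+].[Li+] | intermediate (not isolated)
13 | 4,4'-[(2,5-dibromo-3,6-dimethoxy-1,4-phenylene)bis(oxy)]diphenol | COc1c(Br)c(Oc2ccc(O)cc2)c(OC)c(Br)c1Oc3ccc(O)cc3 | intermediate
14 | 4,4'-[(2,5-dibromo-3,6-dimethoxy-1,4-phenylene)bis(oxy)]bis(2,6-dibromophenol) | COc1c(Br)c(Oc2cc(Br)c(O)c(Br)c2)c(OC)c(Br)c1Oc3cc(Br)c(O)c(Br)c3 | intermediate (not isolated)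
15 | 1,4-dibromo-2,5-dimethoxy-3,6-bis(2,3,5-tribromo-4-hydroxyphenoxy)benzene | COc1c(Br)c(Oc2cc(Br)c(O)c(Br)c2Br)c(OC)c(Br)c1Oc3cc(Br)c(O)c(Br)c3Br | intermediate
16 | 2,5-dibromo-3,6-bis(2,3,5-tribromo-4-hydroxyphenoxy)benzene-1,4-diol (CNP0163357.0) | Oc1c(Br)cc(Oc2c(O)c(Br)c(Oc3cc(Br)c(O)c(Br)c3Br)c(O)c2Br)c(Br)c1Br | target

## Step count and risks

Total step count: 9. Longest linear sequence: 9 steps (1 to 16; 4 and 8 are purchased).

**Step 5 (key step).** The most likely failure is a cycloaddition that is too slow at the alpha-oxygenated, sterically shielded dienophile, so that diene dimerisation and acrylate polymerisation consume the partners or the reaction stops after one arm. The fallback sets out from 7, which would be heated with the more nucleophilic trans-1-methoxy-3-(trimethylsilyloxy)buta-1,3-diene, whose siloxy-side CH2 again bonds to the acrylate CH2. This gives the bis(methoxy silyl enol ether) cycloadduct F1. Dilute acid hydrolyses F1 and eliminates methanol to give the bis(cyclohexenone) diester F2. One IBX dehydrogenation per ring then brings F2 back to the route at 11, with the same bonds and rings formed and half the oxidation work of step 6.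

**Step 8.** The risk is an uneven bromine count: a ring stopping at two bromines or running on to four gives mixtures that are hard to separate. A second risk is ipso attack of bromine at the ether-bearing carbon, followed by oxidative loss of the aryl ether. The fallback sets out from 13 and replaces the last electrophilic bromination by a deprotonative one that can act only once per ring. 13 would be treated with four equivalents of bromine and the reaction stopped at 14, which is isolated; methylation of both phenols (MeI, K2CO3, acetone) gives the tetrabromo tetramethyl ether F3. TMPMgCl·LiCl (about two equivalents, THF, −40 °C) removes one hydrogen per outer ring, from the carbon between the ether oxygen and a bromine, and gives the bis(arylmagnesium chloride) F4; a ring that already carries magnesium resists a second deprotonation. 1,2-Dibromotetrachloroethane then gives the hexabromo tetramethyl ether F5 (identical with A5), and BBr3 cleaves all four methyl ethers, so that the route is rejoined at 16.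

**Step 4.** The formylation may stay incomplete on one arm, and the aqueous carbonate stage may hydrolyse ester groups or let the acrylate polymerise. The fallback sets out from 3: O–H insertion of the carbenoid from methyl 2-diazo-2-(dimethoxyphosphoryl)acetate, catalysed by Rh2(OAc)4 in hot toluene, gives the bis(phosphonoacetate) F6. A Horner–Wadsworth–Emmons reaction of F6 with aqueous formaldehyde and K2CO3 returns to the route at 7 and bypasses 5.

**Step 6.** Four dehydrogenations on one molecule may stall at mixed enone and dienone stages, and prolonged heating with excess oxidant may degrade the material. The fallback sets out from 10: alpha,alpha'-dibromination of each ketone with PhNMe3Br3 in THF gives the tetrabromo bis(ketone) F7 as a stereoisomer mixture. Double dehydrobromination with Li2CO3 and LiBr in DMF at 120 °C rejoins the route at 11. Any ester cleaved by bromide under these conditions would simply aromatise to 13, the next compound of the route.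

## Further compounds

F1 | step 5 | dimethyl 1,1'-[(2,5-dibromo-3,6-dimethoxy-1,4-phenylene)bis(oxy)]bis[2-methoxy-4-(trimethylsilyloxy)cyclohex-3-ene-1-carboxylate], mixture of diastereomers | COc1c(Br)c(OC2(C(OC)C=C(O[Si](C)(C)C)CC2)C(=O)OC)c(OC)c(Br)c1OC3(C(OC)C=C(O[Si](C)(C)C)CC3)C(=O)OC
F2 | step 5 | dimethyl 1,1'-[(2,5-dibromo-3,6-dimethoxy-1,4-phenylene)bis(oxy)]bis(4-oxocyclohex-2-ene-1-carboxylate), mixture of meso and racemic forms | COc1c(Br)c(OC2(C=CC(=O)CC2)C(=O)OC)c(OC)c(Br)c1OC3(C=CC(=O)CC3)C(=O)OC
F3 | step 8 | 1,4-dibromo-2,5-bis(3,5-dibromo-4-methoxyphenoxy)-3,6-dimethoxybenzene | COc1c(Br)c(Oc2cc(Br)c(OC)c(Br)c2)c(OC)c(Br)c1Oc3cc(Br)c(OC)c(Br)c3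
F4 | step 8 | bis(arylmagnesium chloride) of F3, magnesiated on each outer ring at the carbon between the ether oxygen and a bromine | COc1c(Br)c(Oc2cc(Br)c(OC)c(Br)c2[Mg]Cl)c(OC)c(Br)c1Oc3cc(Br)c(OC)c(Br)c3[Mg]Cl
F5 | step 8 | 1,4-dibromo-2,5-dimethoxy-3,6-bis(2,3,5-tribromo-4-methoxyphenoxy)benzene | COc1c(Br)c(Oc2cc(Br)c(OC)c(Br)c2Br)c(OC)c(Br)c1Oc3cc(Br)c(OC)c(Br)c3Br
F6 | step 4 | dimethyl 2,2'-[(2,5-dibromo-3,6-dimethoxy-1,4-phenylene)bis(oxy)]bis[2-(dimethoxyphosphoryl)acetate], mixture of diastereomers | COC(=O)C(Oc1c(Br)c(OC)c(OC(C(=O)OC)P(=O)(OC)OC)c(Br)c1OC)P(=O)(OC)OC
F7 | step 6 | dimethyl 1,1'-[(2,5-dibromo-3,6-dimethoxy-1,4-phenylene)bis(oxy)]bis(3,5-dibromo-4-oxocyclohexane-1-carboxylate), mixture of stereoisomers | COc1c(Br)c(OC2(CC(Br)C(=O)C(Br)C2)C(=O)OC)c(OC)c(Br)c1OC3(CC(Br)C(=O)C(Br)C3)C(=O)OC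
A1 | alternative 1 | 4-hydroxy-3-(4-methoxyphenoxy)-4-[(Z)-2-(4-methoxyphenoxy)ethenyl]cyclobut-2-en-1-one, racemic | O=C1C=C(Oc2ccc(OC)cc2)C1(O)/C=C\Oc3ccc(OC)cc3
A2 | alternative 1 | 2,5-bis(4-methoxyphenoxy)benzene-1,4-diol | Oc1cc(Oc2ccc(OC)cc2)c(O)cc1Oc3ccc(OC)cc3
A3 | alternative 2 | 1,3-dibromo-5-fluoro-2-methoxy-4-nitrobenzene | COc1c(Br)cc(F)c([N+](=O)[O-])c1Br
A4 | alternative 2 | 6,6'-[(2,5-dibromo-3,6-dimethoxy-1,4-phenylene)bis(oxy)]bis(2,4-dibromo-3-methoxyaniline) | COc1c(Br)c(Oc2cc(Br)c(OC)c(Br)c2N)c(OC)c(Br)c1Oc3cc(Br)c(OC)c(Br)c3N
A5 | alternative 2 | 1,4-dibromo-2,5-dimethoxy-3,6-bis(2,3,5-tribromo-4-methoxyphenoxy)benzene | COc1c(Br)c(Oc2cc(Br)c(OC)c(Br)c2Br)c(OC)c(Br)c1Oc3cc(Br)c(OC)c(Br)c3Br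
A6 | alternative 3 | bromanilic acid (2,5-dibromo-3,6-dihydroxy-1,4-benzoquinone) | O=C1C(Br)=C(O)C(=O)C(Br)=C1O
A7 | alternative 3 | 2,3,6-tribromophenol | Oc1c(Br)ccc(Br)c1Br
A8 | alternative 3 | 2,5-dibromo-3,6-bis(2,3,5-tribromo-4-hydroxyphenoxy)-1,4-benzoquinone | O=C1C(Br)=C(Oc2cc(Br)c(O)c(Br)c2Br)C(=O)C(Br)=C1Oc3cc(Br)c(O)c(Br)c3Br
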